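**Plan**

- Retrosynthesis: the seven MOM ethers come off last. The methylcyclohexene (numbered C1 on ring B, C2=C3(CH3), C4H2, C5 aryl, C6 aroyl) is cut at C1–C6 and C4–C5 (Diels–Alder) into a 2'-hydroxychalcone and a flavanone whose ring B carries an (E)-3-methylbuta-1,3-dienyl group. The flavanone is cut at O1–C8a (aryl ether), then at C2–C3 (aldol), and ring B at its bond to the diene (Suzuki–Miyaura).
- Forward: ring B aldehyde with its diene, enol silane of the ring A fluoro ketone, aldol addition, closure of pyranone ring C at O1–C8a, then the cyclohexene ring by cycloaddition, then deprotection.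
- Enabling feature: C8a of ring A is ortho to the C4 carbonyl (the β-carbon of the C4=O/C4a=C8a unit) and meta to O5 and O7, so a fluoride at C8a can be displaced by the oxygen on C2 through a six-membered transition state while the four bonds of C2 stay intact.
- Stereochemistry: C2 (S) is set by a catalyst-controlled Mukaiyama aldol addition and carried through the ring closure unchanged. Cyclohexene C1 (S), C5 (R) and C6 (S) come from a chiral borate-catalyzed exo Diels–Alder reaction of the (E)-chalcone.

Key step: step 9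

Assumption: catalyst antipodes are named from the accepted transition-state models (the faces that must react are given in steps 8 and 12); if a trial run showed the opposite sense, the mirror-image catalyst would be used and nothing else would change.

**Route**

Step 1
Reactants: 1 2,4-dihydroxybenzaldehyde
Product: 2 2,4-bis(methoxymethoxy)benzaldehyde
Conditions: MOMCl (2.5 equiv), Cs2CO3, DMF, 0 °C → rt
Reagents that add atoms: chloromethyl methyl ether (MOMCl), COCCl
Why: Williamson-type O-alkylation (MOM protection), in which Cs2CO3 in DMF should also alkylate the hydrogen-bonded 2-OH.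

Step 2
Reactants: 2 2,4-bis(methoxymethoxy)benzaldehyde
Product: 6 3-iodo-2,4-bis(methoxymethoxy)benzaldehyde, via lithium amino alkoxide 3 (not isolated), via ring-lithiated amino alkoxide 4 (not isolated), via iodinated amino alkoxide 5 (not isolated)
Conditions: 1-methylpiperazine, n-BuLi, THF, −20 °C; then n-BuLi (2.5 equiv), −20 °C; then I2, −78 °C → rt; H2O
Reagents that add atoms: iodine, II
Why: In situ protection of the aldehyde as a lithium α-amino alkoxide (a weak director) should let n-BuLi carry out a directed ortho-metalation at C3, the only position flanked by two MOM ethers, and iodinolysis followed by hydrolytic work-up returns the aldehyde as its 3-iodide.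

Step 3
Reactants: 7 2-methylbut-1-en-3-yne; 8 pinacolborane
Product: 9 4,4,5,5-tetramethyl-2-[(1E)-3-methylbuta-1,3-dien-1-yl]-1,3,2-dioxaborolane
Conditions: Cp2Zr(H)Cl (5 mol %), Et3N (10 mol %), neat, 60 °C
Reagents that add atoms: none
Why: Zirconocene-catalyzed syn, anti-Markovnikov hydroboration of the terminal alkyne should give the (E)-alkenylboronate and leave the 1,1-disubstituted alkene alone.

Step 4
Reactants: 6 3-iodo-2,4-bis(methoxymethoxy)benzaldehyde; 9 4,4,5,5-tetramethyl-2-[(1E)-3-methylbuta-1,3-dien-1-yl]-1,3,2-dioxaborolane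
Product: 10 2,4-bis(methoxymethoxy)-3-[(1E)-3-methylbuta-1,3-dien-1-yl]benzaldehyde
Conditions: PdCl2(dppf) (5 mol %), K3PO4, 1,4-dioxane/H2O, 80 °C
Reagents that add atoms: none
Why: Suzuki–Miyaura coupling of an aryl iodide with an alkenylboronate proceeds with retention of the (E) geometry and tolerates the aldehyde and the MOM ethers.

Step 5
Reactants: 11 5-fluorobenzene-1,3-diol
Product: 12 1-(2-fluoro-4,6-dihydroxyphenyl)ethan-1-one
Conditions: AcOH, BF3·OEt2, 90 °C; then aq. NaOAc
Reagents that add atoms: acetic acid, CC(=O)O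
Why: Friedel–Crafts C-acylation of the resorcinol should occur at C4, para to one hydroxyl and ortho to the other as in resorcinol itself, and any isomer acylated between the hydroxyls would be removed by crystallization.

Step 6
Reactants: 12 1-(2-fluoro-4,6-dihydroxyphenyl)ethan-1-one
Product: 13 1-[2-fluoro-4,6-bis(methoxymethoxy)phenyl]ethan-1-one
Conditions: MOMCl (3 equiv), Cs2CO3, DMF, 0 °C → rt
Reagents that add atoms: chloromethyl methyl ether (MOMCl), COCCl
Why: Williamson-type O-alkylation (MOM protection) of both phenols, the chelated 6-OH included, under conditions too mild for substitution of the aryl fluoride.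

Step 7
Reactants: 13 1-[2-fluoro-4,6-bis(methoxymethoxy)phenyl]ethan-1-one
Product: 14 {[1-(2-fluoro-4,6-bis(methoxymethoxy)phenyl)ethenyl]oxy}trimethylsilane
Conditions: LiHMDS, TMSCl, THF, −78 °C
Reagents that add atoms: chlorotrimethylsilane (TMSCl), C[Si](C)(C)Cl
Why: Kinetic enolization of the methyl ketone with in situ O-silylation (silyl enol ether formation) is standard and the cold conditions leave the aryl fluoride untouched.

Step 8
Reactants: 14 {[1-(2-fluoro-4,6-bis(methoxymethoxy)phenyl)ethenyl]oxy}trimethylsilane; 10 2,4-bis(methoxymethoxy)-3-[(1E)-3-methylbuta-1,3-dien-1-yl]benzaldehyde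
Product: 15 (3S)-3-{2,4-bis(methoxymethoxy)-3-[(1E)-3-methylbuta-1,3-dien-1-yl]phenyl}-1-[2-fluoro-4,6-bis(methoxymethoxy)phenyl]-3-(trimethylsilyloxy)propan-1-one
Conditions: B-butyl oxazaborolidinone from N-tosyl-(R)-tryptophan and BuB(OH)2 (20 mol %), EtCN, −78 °C; non-aqueous work-up, Et3N-treated silica
Reagents that add atoms: none
Why: Catalytic enantioselective Mukaiyama aldol addition, in which the aldehyde bound to the chiral boron Lewis acid is shielded on one face by the indole ring so that the enol silane adds to its Si face and sets C2 as (S), and transfer of the silyl group to the new oxygen gives the silyl ether directly.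

Step 9
Reactants: 15 (3S)-3-{2,4-bis(methoxymethoxy)-3-[(1E)-3-methylbuta-1,3-dien-1-yl]phenyl}-1-[2-fluoro-4,6-bis(methoxymethoxy)phenyl]-3-(trimethylsilyloxy)propan-1-one
Product: 16 (2S)-2-{2,4-bis(methoxymethoxy)-3-[(1E)-3-methylbuta-1,3-dien-1-yl]phenyl}-5,7-bis(methoxymethoxy)-2,3-dihydro-4H-chromen-4-one
Conditions: Bu4N[Ph3SiF2] (TBAT, 10 mol %), DMF, −20 °C → rt; AcOH quench at −20 °C
Reagents that add atoms: none
Why: Proposed new method: fluoride from the initiator removes the trimethylsilyl group, the C2 alkoxide adds to C8a of ring A to give a Meisenheimer anion delocalized onto the C4 carbonyl, and loss of fluoride from C8a restores the arene and passes the fluoride on to the next silyl ether, so that Me3SiF is the only by-product and no external base is present. The closest known reactions are fluoride-catalyzed SNAr etherifications of silyl ethers with activated aryl fluorides and base-mediated intramolecular SNAr closures of alkoxides onto ortho-fluoroaryl ketones, so the desilylative closure of a β-silyloxy ketone to a chroman-4-one is argued by analogy. Pyranone ring C closes as a six-membered ring by addition–elimination, formally a 6-endo-trig attack on the β-carbon of the C4=O/C4a=C8a unit (6-exo with respect to C8a=C8). No new stereocenter is formed, and C2 keeps its (S) configuration because none of its four bonds is made or broken, which is the reason for closing at O1–C8a and not at O1–C2. The step needs chemoselectivity for ring closure over retro-aldol cleavage and β-elimination of the transient alkoxide and over later ring opening of the flavanone: the ortho carbonyl, the meta placement of O5 and O7 and the six-membered transition state should make closure fast, the substoichiometric fluoride keeps the medium free of added base, and the cold acid quench protects the product. Only C8a carries a leaving group, so no regiochemical question arises.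

Step 10
Reactants: 17 1-(2,4-dihydroxyphenyl)ethan-1-one
Product: 18 1-[2-hydroxy-4-(methoxymethoxy)phenyl]ethan-1-one
Conditions: MOMCl (1.1 equiv), K2CO3, acetone, rt
Reagents that add atoms: chloromethyl methyl ether (MOMCl), COCCl
Why: Selective Williamson-type O-alkylation of the 4-OH, since the 2-OH is held in a hydrogen bond to the ketone and should not react under these mild conditions.

Step 11
Reactants: 18 1-[2-hydroxy-4-(methoxymethoxy)phenyl]ethan-1-one; 2 2,4-bis(methoxymethoxy)benzaldehyde
Product: 19 (2E)-3-[2,4-bis(methoxymethoxy)phenyl]-1-[2-hydroxy-4-(methoxymethoxy)phenyl]prop-2-en-1-one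
Conditions: KOH, EtOH/H2O, rt; AcOH to neutral
Reagents that add atoms: none
Why: Claisen–Schmidt condensation gives the (E)-enone by E1cB dehydration, and a 2'-hydroxychalcone without a second ortho hydroxyl should stay open-chain.

Step 12
Reactants: 19 (2E)-3-[2,4-bis(methoxymethoxy)phenyl]-1-[2-hydroxy-4-(methoxymethoxy)phenyl]prop-2-en-1-one; 16 (2S)-2-{2,4-bis(methoxymethoxy)-3-[(1E)-3-methylbuta-1,3-dien-1-yl]phenyl}-5,7-bis(methoxymethoxy)-2,3-dihydro-4H-chromen-4-one
Product: 20 (2S)-2-{3-[(1S,5R,6S)-5-[2,4-bis(methoxymethoxy)phenyl]-6-[2-hydroxy-4-(methoxymethoxy)benzoyl]-3-methylcyclohex-2-en-1-yl]-2,4-bis(methoxymethoxy)phenyl}-5,7-bis(methoxymethoxy)-2,3-dihydro-4H-chromen-4-one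
Conditions: B(OPh)3 (30 mol %), (R)-BINOL (30 mol %), 4 Å MS, PhCF3, 40 °C; chromatographic removal of the endo adduct
Reagents that add atoms: none
Why: Chiral borate-catalyzed Diels–Alder reaction of a 2'-hydroxychalcone, in which the chalcone is held on boron as a phenoxide/carbonyl chelate and the binaphthol shields one face so that the diene adds to the Cα-Re/Cβ-Re face (Cα bears the aroyl group), the 1-aryl-3-methyl diene fixes the regiochemistry, the (E)-alkene gives C5/C6 trans, the exo transition state puts the ring B substituent at C1 trans to the aroyl group at C6, and the remote (2S) center plays no part.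

Step 13
Reactants: 20 (2S)-2-{3-[(1S,5R,6S)-5-[2,4-bis(methoxymethoxy)phenyl]-6-[2-hydroxy-4-(methoxymethoxy)benzoyl]-3-methylcyclohex-2-en-1-yl]-2,4-bis(methoxymethoxy)phenyl}-5,7-bis(methoxymethoxy)-2,3-dihydro-4H-chromen-4-one
Product: 21 Kuwanon L
Conditions: HCl (2 M in MeOH), THF, 40 °C
Reagents that add atoms: none
Why: Acid-catalyzed acetal exchange (MOM cleavage) should pass the seven methoxymethyl groups to methanol as dimethoxymethane under conditions that prenylated flavanones tolerate, without touching C2 or the cyclohexene centers.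

**Compound list**

1 | 2,4-dihydroxybenzaldehyde | O=Cc1ccc(O)cc1O | starting material
2 | 2,4-bis(methoxymethoxy)benzaldehyde | O=Cc1ccc(OCOC)cc1OCOC | intermediate
3 | lithium [2,4-bis(methoxymethoxy)phenyl](4-methylpiperazin-1-yl)methanolate (racemic at the alkoxide carbon) | [Li+].[O-]C(N1CCN(C)CC1)c1ccc(OCOC)cc1OCOC | intermediate
4 | lithium [3-lithio-2,4-bis(methoxymethoxy)phenyl](4-methylpiperazin-1-yl)methanolate | [Li+].[O-]C(N1CCN(C)CC1)c1ccc(OCOC)c([Li])c1OCOC | intermediate
5 | lithium [3-iodo-2,4-bis(methoxymethoxy)phenyl](4-methylpiperazin-1-yl)methanolate | [Li+].[O-]C(N1CCN(C)CC1)c1ccc(OCOC)c(I)c1OCOC | intermediate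
6 | 3-iodo-2,4-bis(methoxymethoxy)benzaldehyde | O=Cc1ccc(OCOC)c(I)c1OCOC | intermediate
7 | 2-methylbut-1-en-3-yne | C=C(C)C#C | starting material
8 | pinacolborane (4,4,5,5-tetramethyl-1,3,2-dioxaborolane) | B1OC(C)(C)C(C)(C)O1 | starting material
9 | 4,4,5,5-tetramethyl-2-[(1E)-3-methylbuta-1,3-dien-1-yl]-1,3,2-dioxaborolane | CC(=C)/C=C/B1OC(C)(C)C(C)(C)O1 | intermediate
10 | 2,4-bis(methoxymethoxy)-3-[(1E)-3-methylbuta-1,3-dien-1-yl]benzaldehyde | CC(=C)/C=C/c1c(OCOC)ccc(C=O)c1OCOC | intermediate
11 | 5-fluorobenzene-1,3-diol | Oc1cc(O)cc(F)c1 | starting material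
12 | 1-(2-fluoro-4,6-dihydroxyphenyl)ethan-1-one | CC(=O)c1c(F)cc(O)cc1O | intermediate
13 | 1-[2-fluoro-4,6-bis(methoxymethoxy)phenyl]ethan-1-one | CC(=O)c1c(F)cc(OCOC)cc1OCOC | intermediate
14 | {[1-(2-fluoro-4,6-bis(methoxymethoxy)phenyl)ethenyl]oxy}trimethylsilane | C=C(O[Si](C)(C)C)c1c(F)cc(OCOC)cc1OCOC | intermediate
15 | (3S)-3-{2,4-bis(methoxymethoxy)-3-[(1E)-3-methylbuta-1,3-dien-1-yl]phenyl}-1-[2-fluoro-4,6-bis(methoxymethoxy)phenyl]-3-(trimethylsilyloxy)propan-1-one | CC(=C)/C=C/c1c(OCOC)ccc([C@@H](O[Si](C)(C)C)CC(=O)c2c(F)cc(OCOC)cc2OCOC)c1OCOC | intermediate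
16 | (2S)-2-{2,4-bis(methoxymethoxy)-3-[(1E)-3-methylbuta-1,3-dien-1-yl]phenyl}-5,7-bis(methoxymethoxy)-2,3-dihydro-4H-chromen-4-one | CC(=C)/C=C/c1c(OCOC)ccc([C@@H]2CC(=O)c3c(OCOC)cc(OCOC)cc3O2)c1OCOC | intermediate
17 | 1-(2,4-dihydroxyphenyl)ethan-1-one | CC(=O)c1ccc(O)cc1O | starting material
18 | 1-[2-hydroxy-4-(methoxymethoxy)phenyl]ethan-1-one | CC(=O)c1ccc(OCOC)cc1O | intermediate
19 | (2E)-3-[2,4-bis(methoxymethoxy)phenyl]-1-[2-hydroxy-4-(methoxymethoxy)phenyl]prop-2-en-1-one | COCOc1ccc(C(=O)/C=C/c2ccc(OCOC)cc2OCOC)c(O)c1 | intermediate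
20 | (2S)-2-{3-[(1S,5R,6S)-5-[2,4-bis(methoxymethoxy)phenyl]-6-[2-hydroxy-4-(methoxymethoxy)benzoyl]-3-methylcyclohex-2-en-1-yl]-2,4-bis(methoxymethoxy)phenyl}-5,7-bis(methoxymethoxy)-2,3-dihydro-4H-chromen-4-one | CC1=C[C@H](c2c(OCOC)ccc([C@@H]3CC(=O)c4c(OCOC)cc(OCOC)cc4O3)c2OCOC)[C@@H](C(=O)c2ccc(OCOC)cc2O)[C@H](c2ccc(OCOC)cc2OCOC)C1 | intermediate
21 | Kuwanon L = (2S)-2-{3-[(1S,5R,6S)-6-(2,4-dihydroxybenzoyl)-5-(2,4-dihydroxyphenyl)-3-methylcyclohex-2-en-1-yl]-2,4-dihydroxyphenyl}-5,7-dihydroxy-2,3-dihydro-4H-chromen-4-one | CC1=C[C@H](c2c(O)ccc([C@@H]3CC(=O)c4c(O)cc(O)cc4O3)c2O)[C@@H](C(=O)c2ccc(O)cc2O)[C@H](c2ccc(O)cc2O)C1 | target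

**Step count and risks**

Total steps: 13. Longest linear sequence: 7 steps (1 → 2 → 4 → 8 → 9 → 12 → 13, or 5 → 6 → 7 → 8 → 9 → 12 → 13).

Steps most likely to fail:

1. Step 9 (proposed new method). The transient C2 alkoxide may undergo retro-aldol cleavage or β-elimination faster than it closes the ring, which would erode the configuration at C2 or divert material to an open-chain enone. Residual fluoride could also open the product ring by enolization. The fallback uses known chemistry, sets out from 15 and comes back to the route at 16; it takes the C4 ketone to the alcohol level for the duration of the ring closure. NaBH4 in MeOH at 0 °C followed by K2CO3/MeOH would reduce the ketone and remove the silyl group to give (1RS,3S)-3-{2,4-bis(methoxymethoxy)-3-[(1E)-3-methylbuta-1,3-dien-1-yl]phenyl}-1-[2-fluoro-4,6-bis(methoxymethoxy)phenyl]propane-1,3-diol F1. KOtBu in NMP at 60–80 °C would then close the ring by intramolecular SNAr of the C2 alkoxide on the now non-activated aryl fluoride, giving (2S,4RS)-2-{2,4-bis(methoxymethoxy)-3-[(1E)-3-methylbuta-1,3-dien-1-yl]phenyl}-5,7-bis(methoxymethoxy)-3,4-dihydro-2H-chromen-4-ol F2. Without a carbonyl there is no retro-aldol path, and the C4 alkoxide cannot reach C8a. Dess–Martin periodinane in CH2Cl2 would restore the C4 ketone and give 16.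

2. Step 8. Facial selectivity may be poor, because the ortho MOM ether can chelate the boron catalyst and a background silyl-cation pathway may compete, and addition to the electron-rich aldehyde may be slow. The fallback sets out from ketone 13 and aldehyde 10 and comes back at 15; it moves the source of chirality from an aldol catalyst to an enone epoxidation. Claisen–Schmidt condensation (Ba(OH)2·8H2O, MeOH, rt) would give (2E)-3-{2,4-bis(methoxymethoxy)-3-[(1E)-3-methylbuta-1,3-dien-1-yl]phenyl}-1-[2-fluoro-4,6-bis(methoxymethoxy)phenyl]prop-2-en-1-one F3. Juliá–Colonna epoxidation (poly-D-leucine, urea–hydrogen peroxide, DBU, THF) would give [(2S,3R)-3-{2,4-bis(methoxymethoxy)-3-[(1E)-3-methylbuta-1,3-dien-1-yl]phenyl}oxiran-2-yl][2-fluoro-4,6-bis(methoxymethoxy)phenyl]methanone F4; the nucleophilic oxidant should leave the diene alone. Reductive opening of the Cα–O bond with the selenoborate made from (PhSe)2 and NaBH4 (EtOH, AcOH, 0 °C) would give (3S)-3-{2,4-bis(methoxymethoxy)-3-[(1E)-3-methylbuta-1,3-dien-1-yl]phenyl}-1-[2-fluoro-4,6-bis(methoxymethoxy)phenyl]-3-hydroxypropan-1-one F5. TMSCl and imidazole in CH2Cl2 would silylate it to 15.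

3. Step 12. Exo/endo and facial selectivity may be poor, and turnover of the borate may be slowed by the many Lewis-basic ethers and by the chelating product; the endo adduct cannot be epimerized to the exo adduct, so a poor ratio costs material directly. The fallback sets out from 19 and 16 and comes back at 20; it drops catalyst control in favour of separation. The cycloaddition would be run with silver nanoparticles on silica (Ag/SiO2) in CH2Cl2 at 50 °C, which activates 2'-hydroxychalcones without a chiral ligand. Because 16 already carries the (2S) center, all cycloadducts are diastereomers, and 20 would be isolated by preparative HPLC. This fallback makes no compound outside the compound list (F0).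

**Further compounds**

F1 | step 9 | (1RS,3S)-3-{2,4-bis(methoxymethoxy)-3-[(1E)-3-methylbuta-1,3-dien-1-yl]phenyl}-1-[2-fluoro-4,6-bis(methoxymethoxy)phenyl]propane-1,3-diol | CC(=C)/C=C/c1c(OCOC)ccc([C@@H](O)CC(O)c2c(F)cc(OCOC)cc2OCOC)c1OCOC
F2 | step 9 | (2S,4RS)-2-{2,4-bis(methoxymethoxy)-3-[(1E)-3-methylbuta-1,3-dien-1-yl]phenyl}-5,7-bis(methoxymethoxy)-3,4-dihydro-2H-chromen-4-ol | CC(=C)/C=C/c1c(OCOC)ccc([C@@H]2CC(O)c3c(OCOC)cc(OCOC)cc3O2)c1OCOC
F3 | step 8 | (2E)-3-{2,4-bis(methoxymethoxy)-3-[(1E)-3-methylbuta-1,3-dien-1-yl]phenyl}-1-[2-fluoro-4,6-bis(methoxymethoxy)phenyl]prop-2-en-1-one | CC(=C)/C=C/c1c(OCOC)ccc(/C=C/C(=O)c2c(F)cc(OCOC)cc2OCOC)c1OCOC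
F4 | step 8 | [(2S,3R)-3-{2,4-bis(methoxymethoxy)-3-[(1E)-3-methylbuta-1,3-dien-1-yl]phenyl}oxiran-2-yl][2-fluoro-4,6-bis(methoxymethoxy)phenyl]methanone | CC(=C)/C=C/c1c(OCOC)ccc([C@H]2O[C@@H]2C(=O)c2c(F)cc(OCOC)cc2OCOC)c1OCOC
F5 | step 8 | (3S)-3-{2,4-bis(methoxymethoxy)-3-[(1E)-3-methylbuta-1,3-dien-1-yl]phenyl}-1-[2-fluoro-4,6-bis(methoxymethoxy)phenyl]-3-hydroxypropan-1-one | CC(=C)/C=C/c1c(OCOC)ccc([C@@H](O)CC(=O)c2c(F)cc(OCOC)cc2OCOC)c1OCOC
F0 | step 12 | none | none
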